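## Structural features

The target is an aryl alkyl ether between O7 of 6,8-dimethoxycoumarin (isofraxidin) and the C11 methylene of an oxidised drimane. The terpenoid part is a trans-fused decalin (ring A: C1–C5 and C10; ring B: C5–C10) with a gem-dimethyl group at C4, an angular methyl at C10, a C8 methyl on a C7=C8 bond conjugated with a C6 ketone, and an isovalerate at C3. There are four stereocentres: C5, C10 and C9 are contiguous, whereas C3 is separated from them by the quaternary C4. Relative to the β C10 methyl, H5 is α (trans fusion), the C9 oxymethylene is α (9-epi-drimane arrangement, H9 β) and the C3 ester is α, that is axial and next to the quaternary carbon. The coumarin lactone and both esters are sensitive to nucleophiles and hydride. The C9 hydrogen is γ to the C6 carbonyl, so base can form the dienolate, which can expel the aryloxide from C11 or scramble C9; the ether must therefore be made last and without base. The real difficulty is ring B: a C6 carbonyl, a C7=C8 bond, and a C9 substituent anti to the angular methyl on a carbon flanked by two fully substituted carbons. The axial C3 oxygen is a second difficulty, since it cannot be reached by substitution at that neopentyl centre. The key step exploits the fact that ring B, its C8 methyl, the C5 stereocentre, and C4 with both its methyls (as an isopropenyl group on C5) are all present in carvone, so ring A needs only the C3–C4 bond.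

## Logic of the disconnections

22 ⇒ 18 + 21. The C9–C11 bond is cut. Ether formation by displacement at C11 would be slow at this β-branched carbon, and base would trigger loss of aryloxide. Cutting C9–C11 instead makes C9 the γ terminus of a silyl dienol ether and C11 an oxocarbenium-type carbon that already carries the whole coumarin. The terpenoid loses one carbon and one stereocentre. The forward step must attack at C9 rather than C7, from the face anti to the C10 methyl, under Lewis-acidic conditions that spare the lactone and esters.

21 ⇒ 20 ⇒ 19. The C–Cl bond is traced back to an O,S-acetal and then the O–CH2 bond is cut. A chloromethyl aryl ether cannot be made from the phenol, formaldehyde and HCl without attack on the ring, whereas the methylthiomethyl ether is stable and is converted by chlorination at sulfur. The forward step needs S-chlorination to outrun halogenation of the electron-rich arene.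

18 ⇒ 16. The O–Si bond is cut and an acetate is restored at C9. A γ-acyloxy enone is a regiochemically unambiguous source of the C6-oxygen dienolate, because two-electron reduction expels the γ leaving group. The problem becomes an enone with oxygen on C9, the former carbonyl carbon of the starting ring. The reduction must spare the C3 ester and the dienolate must be silylated on oxygen.

16 ⇒ 15. The C6 carbonyl is removed. C6 is the only ring methylene allylic to C7=C8, so the oxygen can be introduced by allylic C–H oxidation and need not be carried earlier. The forward step must choose C6 over the C8 methyl and the C9 hydrogen.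

15 ⇒ 14 ⇒ 13 ⇒ 12. The ester C–O bond is cut, then the C3–H bond (hydride), then the ketone is traced to the alcohol of either configuration. The axial C3 oxygen is reached by equatorial delivery of a bulky hydride to the ketone, which also makes the C3 outcome of the ring closure irrelevant. This requires that no other hydride acceptor be present, which is why C9 carries an acetate and not a carbonyl at this stage.

12 ⇒ 11. The C3–C4 bond is cut and ring A is opened. The bicycle becomes a cyclohexene with three appendages, all derived from carvone, in which C5 and C10 are already set trans. The forward step needs hydrogen-atom transfer to the 1,1-disubstituted alkene only, cyclisation faster than reduction of the radical, and rapid reduction of the alkoxy radical.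

11 ⇒ 10 ⇒ 8. The aldehyde is traced to the primary alcohol and the C3–O bond to a terminal alkene. The three-carbon chain then enters as an allyl group. The hydroboration must select the monosubstituted alkene over the isopropenyl group and the ring alkene, which a dialkylborane does, and no ketone may be present.

8 ⇒ 7 ⇒ 6. The acetate is removed and the C9–H bond is cut, returning to the enone. This restores the oxidation level of the starting ring. Only 1,2-selectivity is required, since the configuration created is later destroyed.

6 ⇒ 3 + 4 and 3 ⇒ 1. The C10–C1 and C10–CH3 bonds are cut as two successive kinetic enolate alkylations. The methyl enters first and the allyl group second, so that the larger electrophile adds anti to the isopropenyl group. This places the future ring-A chain trans to it and thereby fixes the trans ring fusion. Both steps need α′- rather than γ-deprotonation.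

## Other disconnections considered

Alternative 1: The cut runs through C5–C10 and C8–C9 together, opening both rings to the acyclic triene A1. A1 is an aryl (Z)-allylic ether whose trisubstituted C9=C10 alkene is tied through C1–C4 to a 6-silyloxy-5,7-diene. Heating would give the bicyclic silyl enol ether A2 by intramolecular Diels–Alder reaction. A Saegusa-type dehydrogenation with Pd(OAc)2 would then give the 7-en-6-one and remove the C8 stereocentre.
- In its favour: one step would form both rings and the C5, C9 and C10 stereocentres. The Z dienophile geometry translates directly into the anti relationship of C11 and the C10 methyl. The C6 oxygen is in place from the start, and the coumarin is attached by simple allylic substitution before any hindered centre exists. On these points (no enone transposition, no C–C bond formation at the congested C9, few steps after ring formation) it is the better plan.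
- Against it: the dienophile is an unactivated trisubstituted alkene facing an electron-rich diene, and the C5–C10 bond joins a carbon next to the quaternary C4 to a fully substituted carbon. Forcing temperatures would be needed, at which the allylic aryl ether can ionise and the silyloxydiene can undergo hydrogen shifts. Ring-fusion and facial selectivity would depend on tether conformation and on the single remote C3 stereocentre. That centre is β in A2 and would still need inversion. A1 also requires separate control of a Z-trisubstituted alkene, a dienol ether geometry and an enantioselective carbinol.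
- Comparison: the chosen plan takes C5 and the fusion relationship from the chiral pool and closes ring A with the fusion outcome fixed beforehand. It pays with a longer functional-group sequence on ring B.

Alternative 2: The cut is at C9–C10, paired with reconnection of C6 to a lactone oxygen. Ring B is opened to the δ-lactone A3, which carries ring A as a tetrasubstituted cyclohexenyl group on its carbinol carbon (C6) and the future C8 methyl. O-Silylation of the lactone enolate and warming would trigger the ring-contracting Ireland–Claisen rearrangement to the acid A4. This forms C9–C10, breaks C6–O and moves the alkene to C5=C6.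
- In its favour: the [3,3] shift is suprafacial and transfers the C6 configuration to the quaternary C10 while fixing C9 in the same transition state. The anti relationship of C11 and the angular methyl is therefore set by a sigmatropic event and not by face-selective attack in the last step. On the reliability of the C9/C10 relationship it is at least the equal of the chosen plan, and C11 arrives early as a carboxyl carbon.
- Against it: the rearrangement must pass through a boat-like transition state and bond a ketene acetal carbon to a tetrasubstituted alkene carbon flanked by a gem-dimethyl group. A4 is still far from the target. It needs C5–H and the C6 carbonyl installed across C5=C6, the C7=C8 unsaturation, reduction of the acid, ether formation by substitution at the β-branched C11, and unmasking, reduction and acylation at C3. A3 itself needs two stereocentres and a hindered vinyl-metal addition.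
- Comparison: it would be clearly longer than the chosen route, but it avoids that route's weakest point, the late C9–C11 bond.

Alternative 3: The terpenoid is left intact and the coumarin is dismantled at the aryl C4a–C8a bond. The C11 alcohol A5 would be joined to dimethyl squarate by vinylogous transesterification. A 3,3-diethoxypropenyl-metal would be added to the carbonyl flanking the terpenyloxy carbon and the tertiary alkoxide methylated to give the cyclobutenone A6. Thermolysis would open the four-membered ring, with the methoxy group rotating outward, to a dienylketene that closes by 6π electrocyclisation and tautomerises to the phenol A7. Acetal hydrolysis and Wittig olefination–lactonisation would then complete the coumarin.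
- In its favour: the aryl–O–C11 bond is made by addition–elimination at an sp2 carbon, which needs neither substitution at C11 nor an aryloxymethyl cation. On this one bond it is better than the chosen plan. The benzannulation also fixes the pattern of the pentasubstituted arene.
- Against it: compound 19 already contains that arene, so five or more steps would rebuild an available ring. The whole terpenoid, including C9, must be finished first, so no real difficulty is removed. The two squarate carbonyls differ only in a remote alkoxy group, so the addition would hardly be regioselective, and the organometallic is incompatible with the C6 enone and C3 ester unless these are masked. The thermolysis and the final olefination–lactonisation expose the base- and heat-sensitive γ-stereocentre and β-aryloxy arrangement.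
- Comparison: both plans finish with a non-basic bond formation, but the chosen plan is shorter by the whole arene synthesis.

Key step: step 7

Remarks on the chemistry:
- Numbering: bicyclic compounds use drimane numbering and β means the face of the C10 methyl. Monocyclic compounds use carvone numbering (C1 = drimane C9, C2 = C8, C3 = C7, C4 = C6, C5 = C5, C6 = C10).
- Precursor design: the C9 carbonyl is carried through the ring closure as its allylic acetate (same skeleton, same C3–C4 bond, same ring closed). The free enone would be a liability toward the dialkylborane used to make the aldehyde and would undergo conjugate reduction by the bulky hydride needed to reset C3. The acetate is in any case the leaving group required at C9 in step 12.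
- Assumption: the carbinol configuration created in step 3 is drawn as the epimer expected from hydride delivery anti to the C6 methyl. It is destroyed in step 12, so the other epimer would serve equally.
- Structure check: (R)-carvone has the C5 configuration that maps onto C5 of the target.

## Route

Step 1
Reactants: 1 (R)-carvone
Product: 3 6-methylcarvone [(5R)-2,6-dimethyl-5-(prop-1-en-2-yl)cyclohex-2-en-1-one; C6 epimer mixture], via carvone lithium dienolate 2 (not isolated)
Conditions: LiN(i-Pr)2, THF, −78 °C; MeI, −78 → 0 °C
Reagents that add atoms: iodomethane, CI
Why: Kinetic deprotonation by the hindered amide removes the α′ proton at C6 (cross-conjugated enolate) and not a γ proton, and the enolate is C-methylated (enolate alkylation); the epimer mixture at C6 is irrelevant because this centre is planarised again in step 2.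

Step 2
Reactants: 3 6-methylcarvone; 4 allyl bromide
Product: 6 (5S,6S)-6-allyl-6-methylcarvone [2,6-dimethyl-6-(prop-2-en-1-yl)-5-(prop-1-en-2-yl)cyclohex-2-en-1-one; allyl trans to isopropenyl], via methylcarvone lithium enolate 5 (not isolated)
Conditions: LiN(i-Pr)2, THF, −78 °C; then 4, DMPU, −78 → 0 °C
Reagents that add atoms: none
Why: The remaining C6 hydrogen is again the kinetically accessible α′ proton; the tetrasubstituted enolate is allylated on the face opposite the adjacent isopropenyl group (enolate alkylation, 1,2-induction), which sets the quaternary centre (later C10) with the chain trans to the isopropenyl group, the relationship that becomes the trans ring fusion.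

Step 3
Reactants: 6 (5S,6S)-6-allyl-6-methylcarvone
Product: 7 (1S,5S,6S)-6-allyl-2,6-dimethyl-5-(prop-1-en-2-yl)cyclohex-2-en-1-ol (hydroxyl cis to the C6 methyl)
Conditions: NaBH4, CeCl3·7H2O, MeOH, −78 → 0 °C
Reagents that add atoms: none
Why: Luche reduction gives clean 1,2-addition of hydride to the hindered enone; delivery anti to the C6 methyl should give mainly the epimer shown, and this configuration is of no consequence because the centre is removed in step 12.

Step 4
Reactants: 7 allylic alcohol
Product: 8 (1S,5S,6S)-6-allyl-2,6-dimethyl-5-(prop-1-en-2-yl)cyclohex-2-en-1-yl acetate
Conditions: Ac2O, pyridine, DMAP (cat.), CH2Cl2, rt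
Reagents that add atoms: acetic anhydride, CC(=O)OC(C)=O
Why: DMAP-catalysed acylation of the hindered secondary allylic alcohol; the acetate masks the former carbonyl through the borane, radical and hydride steps and is the leaving group needed at C9 in step 12.

Step 5
Reactants: 8 allylic acetate
Product: 10 (1S,5S,6S)-6-(3-hydroxypropyl)-2,6-dimethyl-5-(prop-1-en-2-yl)cyclohex-2-en-1-yl acetate, via alkyldisiamylborane 9 (not isolated)
Conditions: Sia2BH (from BH3·SMe2 and 2-methyl-2-butene), THF, 0 °C; then NaBO3·4H2O, H2O, rt
Reagents that add atoms: sodium perborate tetrahydrate NaBO3·4H2O, [Na+].[Na+].O[B-]1(O)OO[B-](O)(O)OO1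
Why: Hydroboration–oxidation: the bulky dialkylborane adds to the monosubstituted allyl terminus far faster than to the 1,1-disubstituted isopropenyl group or the trisubstituted ring alkene and puts boron on the terminal carbon; perborate oxidises the C–B bond under conditions mild enough for the acetate.

Step 6
Reactants: 10 primary alcohol
Product: 11 (1S,5S,6S)-2,6-dimethyl-6-(3-oxopropyl)-5-(prop-1-en-2-yl)cyclohex-2-en-1-yl acetate (the C1-acetoxy form of 6-methyl-6-(3-oxopropyl)carvone)
Conditions: Dess–Martin periodinane, CH2Cl2, 0 °C → rt
Reagents that add atoms: none
Why: Dess–Martin oxidation takes the primary alcohol to the aldehyde under neutral conditions without over-oxidation and without touching the acetate or the alkenes.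

Step 7
Reactants: 11 alkenyl aldehyde
Product: 12 9β-acetoxy-11-nor-drim-7-en-3β-ol (5α-H, 10β-CH3)
Conditions: Fe(acac)3 (0.5 equiv), PhSiH3 (2.5 equiv), EtOH (0.02 M), 60 °C
Reagents that add atoms: none
Why: An iron hydride formed from Fe(acac)3 and PhSiH3 in ethanol transfers a hydrogen atom to the terminal methylene of the isopropenyl group, which becomes the second C4 methyl and leaves a tertiary radical at C4. The radical adds to the aldehyde carbon C3 in a 6-exo-trig closure of ring A, and the alkoxy radical is reduced by divalent iron and protonated by the solvent, which pulls the reversible addition forward. The closest known reaction type is the Mukaiyama-type metal-hydride hydrogen-atom-transfer reductive cyclisation of alkenes onto ketones and aldehydes. Ring A closes through a chair-like transition state with the C5–C4 and C10–C1 bonds both equatorial on ring B; because these bonds were fixed trans in step 2, only the trans-decalin can form. The one new stereocentre, C3, is controlled by that chair, in which the carbonyl oxygen prefers the pseudo-equatorial position (3β) away from the axial hydrogens on C1 and C5; any 3α epimer is compound 14 itself, and both epimers converge at 13. The step needs hydrogen-atom transfer to the 1,1-disubstituted alkene only: the trisubstituted ring alkene is more hindered and deactivated by the allylic acetate, no conjugated acceptor is present, and the C4 radical has no other unsaturated carbon within reach of a five- or six-membered closure. High dilution suppresses bimolecular reduction of the radical.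

Step 8
Reactants: 12 9β-acetoxy-11-nor-drim-7-en-3β-ol
Product: 13 9β-acetoxy-11-nor-drim-7-en-3-one
Conditions: Dess–Martin periodinane, CH2Cl2, rt
Reagents that add atoms: none
Why: Dess–Martin oxidation converts either C3 epimer into the same ketone, so the C3 outcome of the ring closure is erased.

Step 9
Reactants: 13 C3 ketone
Product: 14 9β-acetoxy-11-nor-drim-7-en-3α-ol
Conditions: LiBH(s-Bu)3, THF, −78 °C; then H2O
Reagents that add atoms: none
Why: The bulky trialkylborohydride attacks the C3 ketone from the equatorial direction, since the axial path is blocked for a large reagent by the axial hydrogens on C1 and C5, and so gives the axial 3α alcohol; the ketone is the only reducible group, the hindered acetate being inert at −78 °C.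

Step 10
Reactants: 14 3α alcohol
Product: 15 9β-acetoxy-11-nor-drim-7-en-3α-yl 3-methylbutanoate
Conditions: isovaleryl chloride, pyridine, DMAP, CH2Cl2, 0 → 40 °C
Reagents that add atoms: 3-methylbutanoyl chloride, CC(C)CC(=O)Cl
Why: Acyl-transfer catalysis by DMAP drives esterification of the hindered axial alcohol with the acid chloride; no stereocentre is touched.

Step 11
Reactants: 15 diester
Product: 16 9β-acetoxy-6-oxo-11-nor-drim-7-en-3α-yl 3-methylbutanoate
Conditions: CrO3, 3,5-dimethylpyrazole, CH2Cl2, −20 °C
Reagents that add atoms: chromium trioxide CrO3, O=[Cr](=O)=O
Why: Allylic oxidation by the complex of hexavalent chromium with 3,5-dimethylpyrazole converts the only ring methylene allylic to C7=C8 into a carbonyl, as in the oxidation of cyclohexene-type terpenes and sterols to enones; the C8 methyl is a poorer site and the C9 hydrogen is deactivated by its acetoxy group and screened by C10.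

Step 12
Reactants: 16 γ-acetoxy enone
Product: 18 6-(tert-butyldimethylsilyloxy)-11-nor-drima-6,8-dien-3α-yl 3-methylbutanoate, via diiodosamarium dienolate 17 (not isolated)
Conditions: SmI2 (2.2 equiv), THF–HMPA, −78 °C; then TBSCl, −78 → 0 °C
Reagents that add atoms: tert-butyldimethylsilyl chloride, CC(C)(C)[Si](C)(C)Cl
Why: Two single-electron transfers from SmI2 to the enone give an allylic anion that expels the γ-acetate (the vinylogous form of the reductive cleavage of α-acyloxy ketones), so the dienolate forms with its double bonds fixed at C6=C7 and C8=C9; O-silylation in the presence of HMPA stores it as the dienol ether, and the isolated C3 ester is not reduced under these aprotic conditions.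

Step 13
Reactants: 19 isofraxidin (7-hydroxy-6,8-dimethoxy-2H-chromen-2-one)
Product: 20 6,8-dimethoxy-7-[(methylsulfanyl)methoxy]-2H-chromen-2-one
Conditions: NaH, DMF, 0 °C; MeSCH2Cl, NaI (cat.), rt
Reagents that add atoms: chloromethyl methyl sulfide, CSCCl
Why: Williamson etherification of the acidic phenol with the α-chloro sulfide under iodide catalysis; both ortho positions are substituted, so only O-alkylation is possible, and the lactone is stable to the phenoxide.

Step 14
Reactants: 20 methylthiomethyl ether
Product: 21 7-(chloromethoxy)-6,8-dimethoxy-2H-chromen-2-one
Conditions: SO2Cl2 (1.0 equiv), CH2Cl2, −78 → 0 °C; evaporate, use crude at once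
Reagents that add atoms: sulfuryl chloride SO2Cl2, O=S(=O)(Cl)Cl
Why: Chlorination at sulfur gives a chlorosulfonium ion that collapses to the chloromethyl ether and methanesulfenyl chloride, the standard conversion of O,S-acetals into α-chloro ethers; low temperature and one equivalent keep the reagent away from the arene.

Step 15
Reactants: 18 silyl dienol ether; 21 chloromethyl aryl ether
Product: 22 11-[(6,8-dimethoxy-2-oxo-2H-chromen-7-yl)oxy]-6-oxo-9-epi-drim-7-en-3α-yl 3-methylbutanoate (5α-H, 9β-H, 10β-CH3; the target)
Conditions: ZnBr2 (0.2 equiv), CH2Cl2, 4 Å molecular sieves, −40 → 0 °C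
Reagents that add atoms: none
Why: Lewis-acid-mediated vinylogous Mukaiyama-type alkylation: ZnBr2 activates the α-chloro ether and the silyl dienol ether attacks through its γ carbon C9, the terminus with the largest HOMO coefficient, which restores the C6 ketone and the C7=C8 bond. The electrophile approaches C9 anti to the pseudoaxial C10 methyl, from the α face, which sets C11 α and H9 β as in the target; the conditions are non-basic, so neither the new γ-stereocentre nor the aryl ether is endangered.

## Compound list

1 | (R)-carvone, (5R)-2-methyl-5-(prop-1-en-2-yl)cyclohex-2-en-1-one | CC1=CC[C@H](CC1=O)C(C)=C | starting material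
2 | lithium cross-conjugated dienolate of 1 (O–Li on C1, C1=C6) | CC1=CC[C@H](C=C1O[Li])C(C)=C | intermediate
3 | 6-methylcarvone, (5R)-2,6-dimethyl-5-(prop-1-en-2-yl)cyclohex-2-en-1-one, C6 epimer mixture | CC1=CC[C@H](C(C)C1=O)C(C)=C | intermediate
4 | allyl bromide, 3-bromoprop-1-ene | C=CCBr | starting material
5 | lithium enolate of 3 (O–Li on C1, tetrasubstituted C1=C6) | CC1=CC[C@H](C(C)=C1O[Li])C(C)=C | intermediate
6 | (5S,6S)-2,6-dimethyl-6-(prop-2-en-1-yl)-5-(prop-1-en-2-yl)cyclohex-2-en-1-one | C=CC[C@]1(C)C(=O)C(C)=CC[C@H]1C(C)=C | intermediate
7 | (1S,5S,6S)-2,6-dimethyl-6-(prop-2-en-1-yl)-5-(prop-1-en-2-yl)cyclohex-2-en-1-ol | C=CC[C@]1(C)[C@@H](O)C(C)=CC[C@H]1C(C)=C | intermediate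
8 | (1S,5S,6S)-2,6-dimethyl-6-(prop-2-en-1-yl)-5-(prop-1-en-2-yl)cyclohex-2-en-1-yl acetate | C=CC[C@]1(C)[C@@H](OC(C)=O)C(C)=CC[C@H]1C(C)=C | intermediate
9 | bis(3-methylbutan-2-yl)borane adduct at the terminal carbon of the allyl group of 8 | CC(C)C(C)B(CCC[C@]1(C)[C@@H](OC(C)=O)C(C)=CC[C@H]1C(C)=C)C(C)C(C)C | intermediate
10 | (1S,5S,6S)-6-(3-hydroxypropyl)-2,6-dimethyl-5-(prop-1-en-2-yl)cyclohex-2-en-1-yl acetate | OCCC[C@]1(C)[C@@H](OC(C)=O)C(C)=CC[C@H]1C(C)=C | intermediate
11 | (1S,5S,6S)-2,6-dimethyl-6-(3-oxopropyl)-5-(prop-1-en-2-yl)cyclohex-2-en-1-yl acetate | O=CCC[C@]1(C)[C@@H](OC(C)=O)C(C)=CC[C@H]1C(C)=C | intermediate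
12 | 9β-acetoxy-11-nor-drim-7-en-3β-ol | CC(=O)O[C@H]1C(C)=CC[C@H]2C(C)(C)[C@@H](O)CC[C@]12C | intermediate
13 | 9β-acetoxy-11-nor-drim-7-en-3-one | CC(=O)O[C@H]1C(C)=CC[C@H]2C(C)(C)C(=O)CC[C@]12C | intermediate
14 | 9β-acetoxy-11-nor-drim-7-en-3α-ol | CC(=O)O[C@H]1C(C)=CC[C@H]2C(C)(C)[C@H](O)CC[C@]12C | intermediate
15 | 9β-acetoxy-11-nor-drim-7-en-3α-yl 3-methylbutanoate | CC(=O)O[C@H]1C(C)=CC[C@H]2C(C)(C)[C@H](OC(=O)CC(C)C)CC[C@]12C | intermediate
16 | 9β-acetoxy-6-oxo-11-nor-drim-7-en-3α-yl 3-methylbutanoate | CC(=O)O[C@H]1C(C)=CC(=O)[C@H]2C(C)(C)[C@H](OC(=O)CC(C)C)CC[C@]12C | intermediate
17 | 6-(diiodosamariooxy)-11-nor-drima-6,8-dien-3α-yl 3-methylbutanoate (dienolate of trivalent samarium) | C1=C(C)C=C(O[Sm](I)I)[C@H]2C(C)(C)[C@H](OC(=O)CC(C)C)CC[C@]12C | intermediate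
18 | 6-(tert-butyldimethylsilyloxy)-11-nor-drima-6,8-dien-3α-yl 3-methylbutanoate | C1=C(C)C=C(O[Si](C)(C)C(C)(C)C)[C@H]2C(C)(C)[C@H](OC(=O)CC(C)C)CC[C@]12C | intermediate
19 | isofraxidin, 7-hydroxy-6,8-dimethoxy-2H-chromen-2-one | COc1cc2ccc(=O)oc2c(OC)c1O | starting material
20 | 6,8-dimethoxy-7-[(methylsulfanyl)methoxy]-2H-chromen-2-one | COc1cc2ccc(=O)oc2c(OC)c1OCSC | intermediate
21 | 7-(chloromethoxy)-6,8-dimethoxy-2H-chromen-2-one | COc1cc2ccc(=O)oc2c(OC)c1OCCl | intermediate
22 | 11-[(6,8-dimethoxy-2-oxo-2H-chromen-7-yl)oxy]-6-oxo-9-epi-drim-7-en-3α-yl 3-methylbutanoate | COc1cc2ccc(=O)oc2c(OC)c1OC[C@@H]1C(C)=CC(=O)[C@H]2C(C)(C)[C@H](OC(=O)CC(C)C)CC[C@]12C | target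

## Step count and least certain steps

Total: 15 steps. The longest linear sequence is 13 steps (steps 1–12 and 15, from 1); steps 13 and 14 prepare the coumarin electrophile from 19.

Step 7 (key step). The most likely failure is reversal of the ring closure: the C3 alkoxy radical can fragment back to the stabilised tertiary C4 radical faster than it is reduced, so material drains into plain hydrogenation of the isopropenyl group or reduction of the aldehyde. The fallback sets out from 11 and returns at 13, replacing the reversible carbonyl acceptor by a nitrile. Aldehyde 11 would be converted with I2 in aqueous NH3/THF into (1S,5S,6S)-6-(2-cyanoethyl)-2,6-dimethyl-5-(prop-1-en-2-yl)cyclohex-2-en-1-yl acetate F1. Under the same Fe(acac)3/PhSiH3 conditions the C4 radical would add 6-exo-dig to the nitrile carbon, an addition whose iminyl radical does not readily reopen, to give the ketimine 9β-acetoxy-3-imino-11-nor-drim-7-ene F2. Dilute aqueous acid on work-up hydrolyses it to 13, which also makes step 8 unnecessary.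

Step 11. The most likely failure is loss of site selectivity in the hydrogen abstraction (attack at the C8 methyl or at the well-aligned, acetoxy-bearing C9 hydrogen), together with slow reaction at the hindered C6 methylene. The fallback sets out from 15 and returns at 16 by a polar oxygen transposition. Hydroxyselenation of C7=C8 with N-(phenylseleno)phthalimide and water under acid catalysis should place selenium on C7 from the open α face and water on the tertiary C8, giving 9β-acetoxy-8β-hydroxy-7α-(phenylselanyl)-11-nor-driman-3α-yl 3-methylbutanoate F3. Oxidation with H2O2 and syn elimination of the selenoxide away from the carbinol carbon gives the tertiary allylic alcohol 9β-acetoxy-8β-hydroxy-11-nor-drim-6-en-3α-yl 3-methylbutanoate F4. Pyridinium chlorochromate, [C5H5NH][CrO3Cl], then effects the oxidative 1,3-transposition (chromate ester, [3,3] shift, oxidation) to 16.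

Step 12. The most likely failure is incomplete O-silylation of the dienolate of trivalent samarium, made worse by slow expulsion of the pseudo-equatorial acetate, so that protonation on work-up gives ketones in place of 18. The fallback sets out from 16 and returns at 18 by separating the two events. SmI2 in THF with methanol as proton source would give, by kinetic protonation at C7, the β,γ-unsaturated ketone 6-oxo-11-nor-drim-8-en-3α-yl 3-methylbutanoate F5. Its doubly activated C7 methylene is then removed by soft enolisation (TBSOTf, Et3N, CH2Cl2) to give 18.

Step 15. The most likely failure is slow ionisation of 21, because the electron-poor coumarinyl oxygen stabilises the aryloxymethyl cation poorly; protodesilylation of 18 could then win, and attack at the less hindered C7 could compete with attack at C9. The fallback sets out from 18 and 19 and returns at 22, forming the C9–C11 bond with a small, reactive C1 electrophile and the ether bond separately. Treatment of 18 with aqueous formaldehyde and Yb(OTf)3 (Mukaiyama-type hydroxymethylation) would give 11-hydroxy-6-oxo-9-epi-drim-7-en-3α-yl 3-methylbutanoate F6. A Mitsunobu reaction with 19 (PPh3, diisopropyl azodicarboxylate, THF) would then form the aryl ether under near-neutral conditions.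

Step 14. The most likely failure is electrophilic chlorination or sulfenylation of the electron-rich arene (C5) or of C3 of the pyranone by SO2Cl2 or by the sulfenyl chloride released. The fallback sets out from 19 and returns at 22, using an acyloxymethyl ether as the cation precursor. Compound 19 with bromomethyl acetate and i-Pr2NEt in MeCN would give 7-(acetoxymethoxy)-6,8-dimethoxy-2H-chromen-2-one F7. With TMSOTf in CH2Cl2 at low temperature F7 would alkylate 18 at C9 to give 22 (Lewis-acid activation of an α-acetoxy ether toward a silyl enol ether).

## Further compounds

F1 | step 7 | (1S,5S,6S)-6-(2-cyanoethyl)-2,6-dimethyl-5-(prop-1-en-2-yl)cyclohex-2-en-1-yl acetate | N#CCC[C@]1(C)[C@@H](OC(C)=O)C(C)=CC[C@H]1C(C)=C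
F2 | step 7 | 9β-acetoxy-3-imino-11-nor-drim-7-ene | CC(=O)O[C@H]1C(C)=CC[C@H]2C(C)(C)C(=N)CC[C@]12C
F3 | step 11 | 9β-acetoxy-8β-hydroxy-7α-(phenylselanyl)-11-nor-driman-3α-yl 3-methylbutanoate | CC(=O)O[C@H]1[C@@](C)(O)[C@H]([Se]c3ccccc3)C[C@H]2C(C)(C)[C@H](OC(=O)CC(C)C)CC[C@]12C
F4 | step 11 | 9β-acetoxy-8β-hydroxy-11-nor-drim-6-en-3α-yl 3-methylbutanoate | CC(=O)O[C@H]1[C@@](C)(O)C=C[C@H]2C(C)(C)[C@H](OC(=O)CC(C)C)CC[C@]12C
F5 | step 12 | 6-oxo-11-nor-drim-8-en-3α-yl 3-methylbutanoate | C1=C(C)CC(=O)[C@H]2C(C)(C)[C@H](OC(=O)CC(C)C)CC[C@]12C
F6 | step 15 | 11-hydroxy-6-oxo-9-epi-drim-7-en-3α-yl 3-methylbutanoate | OC[C@@H]1C(C)=CC(=O)[C@H]2C(C)(C)[C@H](OC(=O)CC(C)C)CC[C@]12C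
F7 | step 14 | 7-(acetoxymethoxy)-6,8-dimethoxy-2H-chromen-2-one | COc1cc2ccc(=O)oc2c(OC)c1OCOC(C)=O
A1 | alternative 1 | acyclic triene: isofraxidin (Z)-allylic ether with 3-silyloxy chain and (5Z,7E)-6-silyloxy-5,7-diene | COc1cc2ccc(=O)oc2c(OC)c1OC/C=C(C)\CC[C@H](O[Si](C)(C)C(C)(C)C)C(C)(C)/C=C(O[Si](C)(C)C(C)(C)C)/C=C/C
A2 | alternative 1 | trans-fused bicyclic 6-silyl enol ether with 3β-silyloxy group | COc1cc2ccc(=O)oc2c(OC)c1OC[C@@H]1[C@@H](C)C=C(O[Si](C)(C)C(C)(C)C)[C@H]2C(C)(C)[C@@H](O[Si](C)(C)C(C)(C)C)CC[C@]12C
A3 | alternative 2 | 4-methyl-6-(3,3-ethylenedioxy-2,2,6-trimethylcyclohex-6-en-1-yl... cyclohexenyl)-δ-lactone (4-methyl-6-cyclohexenyltetrahydropyran-2-one) | O=C1C[C@@H](C)C[C@H](O1)C1=C(C)CCC2(OCCO2)C1(C)C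
A4 | alternative 2 | 9-epi-drim-5-en-11-oic acid C3 dioxolane (8,9-dihydro) | OC(=O)[C@@H]1[C@@H](C)CC=C2C(C)(C)C3(OCCO3)CC[C@]12C
A5 | alternative 3 | 11-hydroxy-6-oxo-9-epi-drim-7-en-3α-yl 3-methylbutanoate | OC[C@@H]1C(C)=CC(=O)[C@H]2C(C)(C)[C@H](OC(=O)CC(C)C)CC[C@]12C
A6 | alternative 3 | 4-(3,3-diethoxyprop-1-enyl)-2,4-dimethoxy-3-(drimanyloxy)cyclobut-2-en-1-one (C4 epimer mixture) | CCOC(OCC)/C=C/C1(OC)C(=O)C(OC)=C1OC[C@@H]2C(C)=CC(=O)[C@H]3C(C)(C)[C@H](OC(=O)CC(C)C)CC[C@]23C
A7 | alternative 3 | 2-hydroxy-3,5-dimethoxy-4-(drimanyloxy)benzaldehyde diethyl acetal | CCOC(OCC)c1cc(OC)c(OC[C@@H]2C(C)=CC(=O)[C@H]3C(C)(C)[C@H](OC(=O)CC(C)C)CC[C@]23C)c(OC)c1O
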